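All constants are invented; the rest is arithmetic.

Beside this flask I kept a neighbour in mind, the same scheme charged with 40 mM of substrate, and looked for a number that would carry from one to the other.

substrate 10 mM; gas phase 1.3 mM (held); time 12 min

    gas phase ⇌ dissolved gas, rate k1*(csat - [dissolved gas]) (k1 = 0.20 /s, csat = 1.3 mM)
    substrate + dissolved gas → target (k2 = 5.7 /M/s)
    substrate → side product (k3 = 5.6 × 10⁻⁴ /s)
    crystals ⇌ target, rate k4*(cs4 - [target]) while solid is left; crystals form when [target] > cs4 (cs4 = 4.5 mM, k4 = 1.1 /s)
    target ⇌ isomer of the product (K5 = 0.32, k5 = 0.0062 /s)

- Wednesday's: doubling the dissolution coefficient of step 4, all else as stated
- Monday's: doubling the saturation concentration of gas phase, all else as stated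
- Sunday's: doubling the transfer coefficient of step 1, all else as stated
- Thursday's: doubling the solubility in step 4, all else as stated

- amounts and yields of target count crystals too
- given per volume of solution although it is solid: crystals
- at the start none of the gas is dissolved
- run time (flask): 12 min

* the target and crystals together standing at 12 min, as a percentage of the substrate charged
* the change that raises the amount of target and crystals together at 12 min, in percent of the substrate charged most ("none" if none brings more than 2 percentage points) (Wednesday's / Monday's / Sunday's / Thursday's / none)
* amount of target and crystals together at 12 min, in percent of the substrate charged, after Thursday's

I counted everything in fractions of the charge and folded the solubility, the isomer constant and the charge into one number, 0.594: the room, the fraction of the charge that the solution can hold as target and isomer together before crystals form. The isomer equilibrium relaxes in 0.452 min, short against 12 min, so the isomer takes 0.242 of whatever is dissolved. Where step 2 makes more than the room, the isomer's part is that share of the room, 14.4%; where it makes less, it is that share of what was made.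

One number was not enough: the room has to be held against what step 2 makes. Gas transfer, with a half-life of 0.0578 min, is faster than the use of dissolved gas by step 2, whose half-life is 0.20 min with the substrate as charged, so I took the gas as saturated. Step 2 is then pseudo-first-order, and I reckoned that the selectivity sends 93.0% of the substrate consumed to target. That exceeds the room, so for full consumption I reckoned 78.6% for this flask.

After Thursday's the room of 1.19 is more than the 93.0% made, which gives 70.4%, less than 78.6%. Monday's raises the selectivity and gains 3.4 percentage points, more than 2 points, while Sunday's and Wednesday's change neither the selectivity nor the room as I reckoned them, so I chose Monday's.

The forecast gave 77.3%, Monday's and 69.5%, holding that “Doubling the gas saturation is the only change that clearly beats the side reaction”.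

The simulation of this flask gave 77.0%, Monday's with 4.2 points gained, and 69.3% after Thursday's. At 12.0 min this flask held 14.4% as isomer beside 32.0% as crystals. In the neighbour flask the room is 0.149, which puts the isomer share at 3.61%, and that flask ended with 3.60% as isomer.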